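The amounts came first: [substrate] was charged at 20 mM and [reagent] at 22.0 mM, yet full conversion to double product wants 40.0 mM of reagent, more than the charge, so reagent is the limiting reagent in each flask.

in all of them: time 6.0 d

| flask | substrate | reagent | remark |
|---|---|---|---|
| alder | 20 mM (fed, over 5.0 d) | 22.0 mM | all else is in the flask from the start; the feed brings no volume worth counting |
| ash | 20 mM | 22.0 mM | everything together at the start |
| maple | 20 mM | 22.0 mM (fed, over 5.0 d) | all else is in the flask from the start; the feed brings no volume worth counting |

* the flask with the highest amount of double product, in percent of the substrate charged ("all alike" if they lie within 1.5 percentage points) (alder / ash / maple / all alike)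
* final double product, as a percentage of the substrate charged, in alder
* final double product, as a percentage of the substrate charged, in ash
* final double product, as a percentage of the substrate charged, in maple

I wanted two times: the lifetime of double product and its age at the reading. The lifetime is

τ = 1/k3 = 2.52 d

In ash, substrate has a half-life of 0.88 h and mono adduct one of 0.057 d at the charged concentrations, much shorter than 6.0 d, so I froze the age in ash at 6.0 d. Then

S = exp(−t/τ) = 0.0921

This is the survival factor: the fraction of double product, made at a given moment, that still stands after an age t. In maple, double product made as the feed ended is 1.00 d old at the reading, which gives 0.672. My reckoning gave fractions, not amounts made, and stopped there.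

The forecast named maple, with 9.1 % in alder, 3.2 % in ash and 12.6 % in maple, on the ground that “late-formed product survives best”.

The simulation gave maple, with 9.14 % in alder, 3.16 % in ash and 12.7 % in maple, so the forecast held.

    substrate + reagent → mono adduct (k1 = 0.010 M⁻¹ s⁻¹)
    reagent + mono adduct → double product (k2 = 0.0064 M⁻¹ s⁻¹)
    double product → over-reaction product (k3 = 4.6 × 10⁻⁶ s⁻¹)

Without the loss of double product to over-reaction product, the lead of maple over ash falls from 9.6 percentage points to 0 points. In ash, double and over-reaction product together stand at 32.8 %, and S turns that into 3.02 %, beside the simulated 3.16 %. In the neighbour flask, ash read at 2.5 d, S is 0.370, which gives 12.1 %, and that flask holds 12.7 %.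

The constants were drawn at random within sensible limits, and the outcome is calculated.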